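**Assumption and convention (one line):** the five bought compounds (1, 4, 8, 10, 12) are taken as catalogue chemicals; bicyclic compounds are numbered as in the target (C1 = ring CH2, C2, C3, C3a, C4, C5, C6, C7 = ring carbon bearing the exocyclic methylene, C7a; C1′ = side-chain carbinol carbon), β is the face of the C4 substituent and α the face of H-3a, H-4 and H-7a.

## Retrosynthetic overview

1. Target ⇐ acetylation of the C1′ alcohol ⇐ stereospecific semipinacol 1,2-hydride shift of a spiro 2,3-epoxy alcohol (sets C3, keeps C1′) ⇐ (E)-3-ethylidene-2-ketone.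
2. Glycidate ⇐ Sharpless epoxidation and oxidation of a 2-substituted allyl alcohol grown from a C4 hydroxyethyl arm; C5/C6 trans-diester ⇐ arm-directed β-epoxidation of the ring diene, SN2 opening at allylic C6 by (S)-3-methylpentanoic acid, then C5 acylation.
3. (E)-3-Ethylidene-2-ketone ⇐ 1,2-carbonyl transposition (α-hydroxylation, Wittig, oxidation) of the Diels–Alder C3 ketone.
4. Key disconnection (new): catalytic enantioselective endo Diels–Alder of an (E)-vinylallene with cyclopent-2-enone, which sets C3a, C4 and C7a and delivers the exocyclic methylene directly.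
5. Ring order: five-membered ring bought (cyclopent-2-enone) → six-membered ring by the cycloaddition → transient C5–C6 oxirane → glycidate oxirane → transient spiro-oxirane.

## Route

Step 1
Reactants: 1 (S)-1-bromo-2-methylbutane
Product: 3 (S)-3-methylpentanoic acid, via Grignard reagent 2 (not isolated)
Conditions: Mg, THF, reflux; CO2 (solid), −78 °C → rt; 1 M HCl
Reagents that add atoms: carbon dioxide, O=C=O
Why: Grignard carboxylation adds one carbon while the existing stereocentre, one carbon away from the reacting centre, is untouched and stays (S).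

Step 2
Reactants: 4 ethyl but-2-ynoate
Product: 5 ethyl (E)-3-methylpent-2-enoate
Conditions: EtMgBr (1.1 equiv), CuBr·SMe2 (1.1 equiv), THF, −40 °C; then 4, −78 °C; MeOH, −78 °C; aq NH4Cl
Reagents that add atoms: ethylmagnesium bromide, CC[Mg]Br
Why: syn-carbocupration of the ynoate by ethylcopper followed by protonation of the alkenylcopper at −78 °C (before it can equilibrate through the allenoate) places Et and H cis and gives only the (E)-enoate.

Step 3
Reactants: 5 ethyl (E)-3-methylpent-2-enoate
Product: 6 (E)-3-methylpent-2-enoic acid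
Conditions: LiOH·H2O, THF/H2O, rt; 1 M HCl
Reagents that add atoms: lithium hydroxide, [Li+].[OH-]
Why: saponification of the ester leaves the trisubstituted (E)-alkene unchanged.

Step 4
Reactants: 6 (E)-3-methylpent-2-enoic acid
Product: 7 (E)-3-methylpent-2-enoyl chloride
Conditions: (COCl)2 (1.2 equiv), DMF (cat.), CH2Cl2, 0 °C → rt; evaporate, use crude
Reagents that add atoms: oxalyl chloride, O=C(Cl)C(Cl)=O
Why: acid chloride formation under Vilsmeier catalysis is mild enough to avoid E/Z or β,γ-isomerisation.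

Step 5
Reactants: 8 tert-butyl(but-3-yn-1-yloxy)dimethylsilane
Product: 9 (E)-alkenyl pinacol boronate
Conditions: pinacolborane (1.1 equiv), Cp2Zr(H)Cl (5 mol%), Et3N (10 mol%), neat, 60 °C
Reagents that add atoms: pinacolborane, B1OC(C)(C)C(C)(C)O1
Why: zirconocene hydride-catalysed syn-hydroboration of the terminal alkyne puts boron on the terminal carbon and gives only the (E)-alkenylboronate.

Step 6
Reactants: 9 (E)-alkenyl pinacol boronate; 10 methyl prop-2-yn-1-yl carbonate
Product: 11 (E)-tert-butyl(hepta-3,5,6-trien-1-yloxy)dimethylsilane (vinylallene)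
Conditions: Pd(PPh3)4 (5 mol%), THF, 60 °C, no added base
Reagents that add atoms: none
Why: Suzuki–Miyaura-type coupling of a propargylic carbonate, in which SN2′ oxidative addition to zerovalent palladium and loss of CO2 give an allenylpalladium methoxide that transmetallates with the boronate and reductively eliminates to the terminal allene with retention of the (E)-alkene.

Step 7
Reactants: 11 (E)-vinylallene; 12 cyclopent-2-en-1-one
Product: 13 cis-fused ketone 4β-[2-(tert-butyldimethylsilyloxy)ethyl]-7-methylidene-1,2,3a,4,7,7a-hexahydro-3H-inden-3-one (H-3a, H-4, H-7a all α; C5=C6)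
Conditions: (S)-3,3-diphenyl-1-(2-methylphenyl)tetrahydro-1H,3H-pyrrolo[1,2-c][1,3,2]oxazaborole (20 mol%) activated with HN(SO2CF3)2 (18 mol%), 11 (1.5 equiv), CH2Cl2, −78 → −40 °C
Reagents that add atoms: none
Why: Proposed new method: the protonated (S)-oxazaborolidine binds the enone carbonyl (held by the α-C–H···O contact typical of cyclic enones) and shields one face, the vinylallene adds from the open face through an endo transition state in which its unhindered sp terminus bonds first to the enone β-carbon while the developing positive charge sits at the alkyl-bearing terminus, so that C7a, C3a and C4 are set all-cis, the regiochemistry is "ortho" and the exocyclic methylene is delivered directly (the (S)-catalyst is the enantiomer predicted by the usual pre-transition-state model to give 13, the mirror-image catalyst would give its enantiomer); the closest known reactions are oxazaborolidinium-catalysed enantioselective Diels–Alder additions of acyclic 1,3-dienes to cyclopent-2-enone and thermal or achiral-Lewis-acid Diels–Alder reactions of vinylallenes.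

Step 8
Reactants: 13 cis-fused C3 ketone
Product: 15 2α-(trimethylsilyloxy) C3 ketone, via potassium alkoxide 14 (not isolated)
Conditions: KN(SiMe3)2 (1.1 equiv), THF, −78 °C; 2-(phenylsulfonyl)-3-phenyloxaziridine (1.3 equiv), −78 °C; Me3SiCl (2 equiv), −78 → 0 °C
Reagents that add atoms: 2-(phenylsulfonyl)-3-phenyloxaziridine, O=S(=O)(N1OC1c1ccccc1)c1ccccc1; chlorotrimethylsilane, C[Si](C)(C)Cl
Why: kinetic deprotonation occurs at the unhindered C2 methylene and not at the ring-fusion C3a–H, the enolate is hydroxylated from the convex α face (Davis α-hydroxylation), and in-flask silylation prevents α-ketol isomerisation in the next step.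

Step 9
Reactants: 15 2α-(trimethylsilyloxy) C3 ketone
Product: 17 3-[(E)-ethylidene]-4β-[2-(tert-butyldimethylsilyloxy)ethyl]-7-methylidene-2,3,3a,4,7,7a-hexahydro-1H-inden-2α-ol (any Z isomer is corrected in step 10), via silyl ether 16 (not isolated)
Conditions: EtPPh3Br (3 equiv), KOtBu (2.8 equiv), THF, 0 → 45 °C; then K2CO3, MeOH, 0 °C
Reagents that add atoms: ethyltriphenylphosphonium bromide, CC[P+](c1ccccc1)(c1ccccc1)c1ccccc1.[Br-]
Why: Wittig ethylidenation of the α-silyloxy ketone installs both side-chain carbons at C3 and carbonate methanolysis removes only the labile Me3Si ether, the E/Z ratio being irrelevant because it is corrected thermodynamically in step 10.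

Step 10
Reactants: 17 allylic alcohol
Product: 18 (E)-enone 3-[(E)-ethylidene]-4β-[2-(tert-butyldimethylsilyloxy)ethyl]-7-methylidene-1,3,3a,4,7,7a-hexahydro-2H-inden-2-one
Conditions: Dess–Martin periodinane, NaHCO3, CH2Cl2, 0 °C → rt; then DABCO (20 mol%), CH2Cl2, rt
Reagents that add atoms: none
Why: Dess–Martin oxidation of the allylic alcohol gives the exocyclic enone and amine-catalysed addition–elimination equilibrates the alkene to the more stable (E)-isomer (methyl anti to the carbonyl), which completes a 1,2-carbonyl transposition with alkylidenation.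

Step 11
Reactants: 18 (E)-enone silyl ether
Product: 19 (E)-enone primary alcohol (4β-(2-hydroxyethyl))
Conditions: HF·pyridine, pyridine, THF, 0 °C
Reagents that add atoms: none
Why: buffered fluoride desilylation cleaves the primary silyl ether without touching the enone or the diene.

Step 12
Reactants: 19 (E)-enone primary alcohol
Product: 20 5β,6β-epoxide (vinyl oxirane) of 19
Conditions: VO(acac)2 (5 mol%), t-BuOOH (1.5 equiv), CH2Cl2, 0 °C
Reagents that add atoms: tert-butyl hydroperoxide, CC(C)(C)OO
Why: hydroxyl-directed vanadium-catalysed epoxidation, in which the vanadate ester of the C4 hydroxyethyl arm reaches only the nearer C5=C6 bond and only its β face, so the oxirane forms syn to the arm while the exocyclic methylene and the electron-poor enone are left alone.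

Step 13
Reactants: 20 vinyl oxirane; 3 (S)-3-methylpentanoic acid
Product: 21 5β-hydroxy-6α-[(S)-3-methylpentanoyloxy] compound (4β-(2-hydroxyethyl))
Conditions: 3 (3 equiv), Ti(OiPr)4 (20 mol%), CH2Cl2, 0 °C → rt
Reagents that add atoms: none
Why: Lewis-acid-assisted SN2 opening of the vinyl oxirane by the carboxylic acid occurs at the allylic carbon C6 with inversion (the trans-diaxial Fürst–Plattner mode that keeps the C4 arm equatorial), which sets 6α-O-acyl and 5β-OH and differentiates the two oxygens in one operation.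

Step 14
Reactants: 21 diol monoester
Product: 22 primary triethylsilyl ether of 21 (5β-OH free)
Conditions: Et3SiCl (1.1 equiv), imidazole, CH2Cl2, −20 °C
Reagents that add atoms: chlorotriethylsilane, CC[Si](Cl)(CC)CC
Why: silyl ether formation is selective for the primary alcohol over the hindered axial C5–OH.

Step 15
Reactants: 22 5β-alcohol; 7 (E)-3-methylpent-2-enoyl chloride
Product: 23 5β-[(E)-3-methylpent-2-enoyloxy]-6α-[(S)-3-methylpentanoyloxy] diester (primary triethylsilyl ether)
Conditions: 7 (1.5 equiv), pyridine, DMAP (10 mol%), CH2Cl2, 0 °C → rt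
Reagents that add atoms: none
Why: DMAP-catalysed acylation of the only free hydroxyl, in which pyridine as a weak base limits deconjugation through the vinylketene and the trans-diaxial C5/C6 arrangement rules out acyl migration.

Step 16
Reactants: 23 diester triethylsilyl ether
Product: 25 aldehyde (C4 2-oxoethyl), via primary alcohol 24 (not isolated)
Conditions: (COCl)2 (3 equiv), DMSO (6 equiv), CH2Cl2, −78 → −40 °C; Et3N, −78 → 0 °C
Reagents that add atoms: none
Why: Swern conditions cleave the primary triethylsilyl ether through the HCl formed in the flask and oxidise the liberated alcohol to the aldehyde (Swern oxidation) without affecting esters, enone or alkenes.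

Step 17
Reactants: 25 aldehyde
Product: 27 2-substituted acrolein (C4 3-oxoprop-1-en-2-yl), via Mannich base 26 (not isolated)
Conditions: CH2=NMe2 I (Eschenmoser's salt, 3 equiv), Et3N (5 equiv), CH2Cl2, rt
Reagents that add atoms: N,N-dimethylmethyleneiminium iodide, C=[N+](C)C.[I-]
Why: Mannich reaction of the aldehyde enol followed by amine-promoted β-elimination (α-methylenation) converts the only enolisable aldehyde position into the 2-substituted acrolein.

Step 18
Reactants: 27 2-substituted acrolein
Product: 28 allylic alcohol (C4 3-hydroxyprop-1-en-2-yl)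
Conditions: NaBH4 (1 equiv), MeOH/CH2Cl2 (1:1), −78 °C
Reagents that add atoms: none
Why: at −78 °C NaBH4 reduces the aldehyde much faster than the conjugated ring ketone (chemoselective 1,2-reduction) and gives the 2-substituted allylic alcohol needed for asymmetric epoxidation.

Step 19
Reactants: 28 allylic alcohol
Product: 29 epoxy alcohol (C4 (S)-2-(hydroxymethyl)oxiran-2-yl)
Conditions: Ti(OiPr)4 (10 mol%), L-(+)-diethyl tartrate (12 mol%), t-BuOOH (2 equiv), 4 Å molecular sieves, CH2Cl2, −20 °C
Reagents that add atoms: tert-butyl hydroperoxide, CC(C)(C)OO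
Why: Sharpless asymmetric epoxidation activates only the allylic alcohol alkene, and L-(+)-diethyl tartrate delivers oxygen to the face that gives the (S)-epoxy alcohol (reagent control as for 2-alkylprop-2-en-1-ols), which becomes the (R)-glycidate after oxidation.

Step 20
Reactants: 29 epoxy alcohol
Product: 31 glycidic acid (C4 (R)-2-carboxyoxiran-2-yl), via epoxy aldehyde 30 (not isolated)
Conditions: TEMPO (20 mol%), PhI(OAc)2 (2.5 equiv), MeCN/pH 7 phosphate buffer, 0 °C → rt
Reagents that add atoms: water, O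
Why: oxoammonium (TEMPO) oxidation takes the primary alcohol to the aldehyde and, through its hydrate, to the carboxylic acid, and the quaternary oxirane carbon cannot epimerise.

Step 21
Reactants: 31 glycidic acid
Product: 32 methyl (R)-glycidate (E)-enone
Conditions: Me3SiCHN2 (1.5 equiv), PhH/MeOH (4:1), 0 °C
Reagents that add atoms: (trimethylsilyl)diazomethane, C[Si](C)(C)C=[N+]=[N-]
Why: methyl ester formation by diazomethane generated from Me3SiCHN2 and methanol is fast and neutral, so the glycidic acid and the allylic ester survive.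

Step 22
Reactants: 32 methyl glycidate (E)-enone
Product: 33 2β-allylic alcohol
Conditions: NaBH4 (1.2 equiv), CeCl3·7H2O (1.2 equiv), MeOH, −78 °C
Reagents that add atoms: none
Why: Luche 1,2-reduction of the enone, in which hydride attacks C2 from the convex α face of the cis-fused bicycle and sets the 2β-hydroxyl syn to the later C3–O bond.

Step 23
Reactants: 33 2β-allylic alcohol
Product: 34 spiro epoxy alcohol (2β-OH; C3–C1′ oxirane with oxygen on the β face, C1′ S)
Conditions: VO(acac)2 (5 mol%), t-BuOOH (1.5 equiv), CH2Cl2, 0 °C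
Reagents that add atoms: tert-butyl hydroperoxide, CC(C)(C)OO
Why: hydroxyl-directed vanadium-catalysed epoxidation delivers oxygen to the β face of the (E)-ethylidene bond syn to the 2β-OH, which fixes C1′ as (S) and leaves the non-allylic alkenes untouched.

Step 24
Reactants: 34 spiro epoxy alcohol
Product: 35 β-hydroxy ketone (2-oxo; 3β-[(S)-1-hydroxyethyl]; H-3 α)
Conditions: BF3·OEt2 (30 mol%), CH2Cl2, −78 °C; Et3N quench
Reagents that add atoms: none
Why: Lewis-acid-promoted semipinacol rearrangement of the 2,3-epoxy alcohol, in which the tertiary C3–O bond ionises and the antiperiplanar α-hydrogen on C2 shifts to C3 with inversion while C2 becomes the ketone, so H-3 is α (side chain β), the C1′–O bond is retained and the aldol-type product forms without any enolate.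

Step 25
Reactants: 35 β-hydroxy ketone
Product: 36 target, methyl (2R)-2-[(3R,3aR,4R,5R,6R,7aS)-3-[(1S)-1-acetoxyethyl]-7-methylidene-5-[(2E)-3-methylpent-2-enoyloxy]-6-[(3S)-3-methylpentanoyloxy]-2-oxooctahydro-1H-inden-4-yl]oxirane-2-carboxylate
Conditions: Ac2O (3 equiv), pyridine, DMAP (5 mol%), CH2Cl2, 0 °C
Reagents that add atoms: acetic anhydride, CC(=O)OC(C)=O
Why: DMAP-catalysed acetylation of the secondary alcohol at 0 °C is short and mild enough to avoid β-elimination or epimerisation of the β-acetoxy ketone.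

## Compound list

1 | (S)-1-bromo-2-methylbutane | BrC[C@@H](C)CC | starting material
2 | (S)-(2-methylbutyl)magnesium bromide (not isolated) | Br[Mg]C[C@@H](C)CC | intermediate
3 | (S)-3-methylpentanoic acid | OC(=O)C[C@@H](C)CC | intermediate
4 | ethyl but-2-ynoate | CCOC(=O)C#CC | starting material
5 | ethyl (E)-3-methylpent-2-enoate | CCOC(=O)/C=C(\C)CC | intermediate
6 | (E)-3-methylpent-2-enoic acid | OC(=O)/C=C(\C)CC | intermediate
7 | (E)-3-methylpent-2-enoyl chloride | ClC(=O)/C=C(\C)CC | intermediate
8 | tert-butyl(but-3-yn-1-yloxy)dimethylsilane | C#CCCO[Si](C)(C)C(C)(C)C | starting material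
9 | (E)-tert-butyldimethyl{[4-(4,4,5,5-tetramethyl-1,3,2-dioxaborolan-2-yl)but-3-en-1-yl]oxy}silane | CC(C)(C)[Si](C)(C)OCC/C=C/B1OC(C)(C)C(C)(C)O1 | intermediate
10 | methyl prop-2-yn-1-yl carbonate | C#CCOC(=O)OC | starting material
11 | (E)-tert-butyl(hepta-3,5,6-trien-1-yloxy)dimethylsilane | C=C=C/C=C/CCO[Si](C)(C)C(C)(C)C | intermediate
12 | cyclopent-2-en-1-one | O=C1C=CCC1 | starting material
13 | cis-fused ketone, 4β-[2-(tert-butyldimethylsilyloxy)ethyl]-7-methylidene-1,2,3a,4,7,7a-hexahydro-3H-inden-3-one, H-3a/H-4/H-7a all α | C=C1[C@H]2CCC(=O)[C@H]2[C@@H](CCO[Si](C)(C)C(C)(C)C)C=C1 | intermediate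
14 | potassium 2α-alkoxide of the 2-hydroxy derivative of 13 (not isolated) | C=C1[C@H]2C[C@H]([O-])C(=O)[C@H]2[C@@H](CCO[Si](C)(C)C(C)(C)C)C=C1.[K+] | intermediate
15 | 2α-(trimethylsilyloxy) derivative of 13 | C=C1[C@H]2C[C@H](O[Si](C)(C)C)C(=O)[C@H]2[C@@H](CCO[Si](C)(C)C(C)(C)C)C=C1 | intermediate
16 | 3-[(E)-ethylidene]-2α-(trimethylsilyloxy) triene (not isolated; E shown) | C=C1[C@H]2C[C@H](O[Si](C)(C)C)/C(=C/C)[C@H]2[C@@H](CCO[Si](C)(C)C(C)(C)C)C=C1 | intermediate
17 | 3-[(E)-ethylidene]-4β-[2-(tert-butyldimethylsilyloxy)ethyl]-7-methylidene-2,3,3a,4,7,7a-hexahydro-1H-inden-2α-ol (E shown) | C=C1[C@H]2C[C@H](O)/C(=C/C)[C@H]2[C@@H](CCO[Si](C)(C)C(C)(C)C)C=C1 | intermediate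
18 | 3-[(E)-ethylidene]-4β-[2-(tert-butyldimethylsilyloxy)ethyl]-7-methylidene-1,3,3a,4,7,7a-hexahydro-2H-inden-2-one | C=C1[C@H]2CC(=O)/C(=C/C)[C@H]2[C@@H](CCO[Si](C)(C)C(C)(C)C)C=C1 | intermediate
19 | 3-[(E)-ethylidene]-4β-(2-hydroxyethyl)-7-methylidene-1,3,3a,4,7,7a-hexahydro-2H-inden-2-one | C=C1[C@H]2CC(=O)/C(=C/C)[C@H]2[C@@H](CCO)C=C1 | intermediate
20 | 5β,6β-epoxide of 19 (vinyl oxirane) | C=C1[C@H]2CC(=O)/C(=C/C)[C@H]2[C@@H](CCO)[C@H]3O[C@H]31 | intermediate
21 | 3-[(E)-ethylidene]-5β-hydroxy-4β-(2-hydroxyethyl)-7-methylidene-6α-[(S)-3-methylpentanoyloxy]octahydro-2H-inden-2-one | C=C1[C@H]2CC(=O)/C(=C/C)[C@H]2[C@@H](CCO)[C@@H](O)[C@@H]1OC(=O)C[C@@H](C)CC | intermediate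
22 | primary triethylsilyl ether of 21 | C=C1[C@H]2CC(=O)/C(=C/C)[C@H]2[C@@H](CCO[Si](CC)(CC)CC)[C@@H](O)[C@@H]1OC(=O)C[C@@H](C)CC | intermediate
23 | 5β-[(E)-3-methylpent-2-enoyl] ester of 22 | C=C1[C@H]2CC(=O)/C(=C/C)[C@H]2[C@@H](CCO[Si](CC)(CC)CC)[C@@H](OC(=O)/C=C(\C)CC)[C@@H]1OC(=O)C[C@@H](C)CC | intermediate
24 | primary alcohol from 23 (not isolated) | C=C1[C@H]2CC(=O)/C(=C/C)[C@H]2[C@@H](CCO)[C@@H](OC(=O)/C=C(\C)CC)[C@@H]1OC(=O)C[C@@H](C)CC | intermediate
25 | aldehyde, C4 2-oxoethyl diester | C=C1[C@H]2CC(=O)/C(=C/C)[C@H]2[C@@H](CC=O)[C@@H](OC(=O)/C=C(\C)CC)[C@@H]1OC(=O)C[C@@H](C)CC | intermediate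
26 | Mannich base, C4 3-(dimethylamino)-1-oxopropan-2-yl (not isolated; epimers at the new carbon) | C=C1[C@H]2CC(=O)/C(=C/C)[C@H]2[C@@H](C(CN(C)C)C=O)[C@@H](OC(=O)/C=C(\C)CC)[C@@H]1OC(=O)C[C@@H](C)CC | intermediate
27 | 2-substituted acrolein, C4 3-oxoprop-1-en-2-yl | C=C1[C@H]2CC(=O)/C(=C/C)[C@H]2[C@@H](C(=C)C=O)[C@@H](OC(=O)/C=C(\C)CC)[C@@H]1OC(=O)C[C@@H](C)CC | intermediate
28 | allylic alcohol, C4 3-hydroxyprop-1-en-2-yl | C=C1[C@H]2CC(=O)/C(=C/C)[C@H]2[C@@H](C(=C)CO)[C@@H](OC(=O)/C=C(\C)CC)[C@@H]1OC(=O)C[C@@H](C)CC | intermediate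
29 | epoxy alcohol, C4 (S)-2-(hydroxymethyl)oxiran-2-yl | C=C1[C@H]2CC(=O)/C(=C/C)[C@H]2[C@@H]([C@]2(CO)CO2)[C@@H](OC(=O)/C=C(\C)CC)[C@@H]1OC(=O)C[C@@H](C)CC | intermediate
30 | epoxy aldehyde, C4 (R)-2-formyloxiran-2-yl (not isolated) | C=C1[C@H]2CC(=O)/C(=C/C)[C@H]2[C@@H]([C@]2(C=O)CO2)[C@@H](OC(=O)/C=C(\C)CC)[C@@H]1OC(=O)C[C@@H](C)CC | intermediate
31 | glycidic acid, C4 (R)-2-carboxyoxiran-2-yl | C=C1[C@H]2CC(=O)/C(=C/C)[C@H]2[C@@H]([C@]2(C(=O)O)CO2)[C@@H](OC(=O)/C=C(\C)CC)[C@@H]1OC(=O)C[C@@H](C)CC | intermediate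
32 | methyl (R)-glycidate (E)-enone | C=C1[C@H]2CC(=O)/C(=C/C)[C@H]2[C@@H]([C@]2(C(=O)OC)CO2)[C@@H](OC(=O)/C=C(\C)CC)[C@@H]1OC(=O)C[C@@H](C)CC | intermediate
33 | 2β-allylic alcohol from 32 | C=C1[C@H]2C[C@@H](O)/C(=C/C)[C@H]2[C@@H]([C@]2(C(=O)OC)CO2)[C@@H](OC(=O)/C=C(\C)CC)[C@@H]1OC(=O)C[C@@H](C)CC | intermediate
34 | spiro epoxy alcohol, 2β-OH, C3–C1′ oxirane with β oxygen, C1′ S | C=C1[C@H]2C[C@@H](O)[C@@]3(O[C@H]3C)[C@H]2[C@@H]([C@]2(C(=O)OC)CO2)[C@@H](OC(=O)/C=C(\C)CC)[C@@H]1OC(=O)C[C@@H](C)CC | intermediate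
35 | β-hydroxy ketone, 3β-[(S)-1-hydroxyethyl]-2-oxo, H-3 α | C=C1[C@H]2CC(=O)[C@@H]([C@H](C)O)[C@H]2[C@@H]([C@]2(C(=O)OC)CO2)[C@@H](OC(=O)/C=C(\C)CC)[C@@H]1OC(=O)C[C@@H](C)CC | intermediate
36 | methyl (2R)-2-[(3R,3aR,4R,5R,6R,7aS)-3-[(1S)-1-acetoxyethyl]-7-methylidene-5-[(2E)-3-methylpent-2-enoyloxy]-6-[(3S)-3-methylpentanoyloxy]-2-oxooctahydro-1H-inden-4-yl]oxirane-2-carboxylate | C=C1[C@H]2CC(=O)[C@@H]([C@H](C)OC(C)=O)[C@H]2[C@@H]([C@]2(C(=O)OC)CO2)[C@@H](OC(=O)/C=C(\C)CC)[C@@H]1OC(=O)C[C@@H](C)CC | target

## Step count and risks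

Total step count: 25. Longest linear sequence: 21 steps (8 → 36, steps 5 to 25).

The three steps most likely to fail are the new cycloaddition (step 7), the oxirane opening by the carboxylic acid (step 13) and the semipinacol rearrangement (step 24).

The cycloaddition of step 7 is unprecedented for a vinylallene under oxazaborolidinium catalysis and may give low enantioselectivity or diene decomposition by the strong acid. The fallback sets out from 11 and 12 and comes back at 13. An achiral Lewis acid (EtAlCl2, CH2Cl2, −78 °C) promotes the same endo, "ortho" Diels–Alder reaction, a known type of vinylallene cycloaddition, and gives the racemic Diels–Alder ketone F1. The enantiomers are then separated by preparative chromatography on a chiral stationary phase (cellulose tris(3,5-dimethylphenylcarbamate), CO2/MeOH) to give 13, so the absolute configuration comes from resolution instead of catalyst control.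

The opening of step 13 may suffer from SN2′ attack at the exocyclic methylene or from ionisation at C6. The fallback sets out from 20 and comes back at 22. Zerovalent-palladium-catalysed insertion of CO2 (Pd(PPh3)4, CO2 1 atm, THF, 0 °C) converts the vinyl oxirane with net retention into the cis-fused 5β,6β-cyclic carbonate F2. The primary alcohol is silylated (Et3SiCl, imidazole) to the carbonate silyl ether F3, and K2CO3 in MeOH removes the carbonate to give the 5β,6β-diol F4. A Mitsunobu esterification with 3 (PPh3, DIAD, toluene, 0 °C) then reacts at the more reactive allylic C6 hydroxyl with inversion and gives 22.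

The rearrangement of step 24 may be diverted to a Meinwald-type methyl ketone or to dehydration. The fallback sets out from 32 and comes back at 35, replacing steps 22 to 24. Copper-catalysed enantioselective conjugate borylation of the (E)-enone (CuCl, NaOtBu, the Josiphos ligand 1-[2-(diphenylphosphino)ferrocenyl]ethyldicyclohexylphosphine, B2pin2, MeOH, THF) adds boron to C1′ and protonates C3 from the convex α face to give the β-boryl ketone F5. The ligand enantiomer is chosen to deliver boron to the β face of the alkene, which goes against the substrate's own facial bias, so the diastereomer ratio must be checked. Oxidation with NaBO3·4H2O in THF/H2O replaces boron by hydroxyl with retention and gives 35.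

Further compounds
F1 | step 7 | racemic Diels–Alder ketone (13 together with its enantiomer) | C=C1[C@H]2CCC(=O)[C@H]2[C@@H](CCO[Si](C)(C)C(C)(C)C)C=C1.C=C1[C@@H]2CCC(=O)[C@@H]2[C@H](CCO[Si](C)(C)C(C)(C)C)C=C1
F2 | step 13 | 5β,6β-cyclic carbonate of the cis-diol, 4β-(2-hydroxyethyl) (E)-enone | C=C1[C@H]2CC(=O)/C(=C/C)[C@H]2[C@@H](CCO)[C@H]3OC(=O)O[C@H]31
F3 | step 13 | primary triethylsilyl ether of F2 | C=C1[C@H]2CC(=O)/C(=C/C)[C@H]2[C@@H](CCO[Si](CC)(CC)CC)[C@H]3OC(=O)O[C@H]31
F4 | step 13 | 5β,6β-diol, 4β-[2-(triethylsilyloxy)ethyl] (E)-enone | C=C1[C@H]2CC(=O)/C(=C/C)[C@H]2[C@@H](CCO[Si](CC)(CC)CC)[C@@H](O)[C@H]1O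
F5 | step 24 | β-boryl ketone, 3β-[(S)-1-(4,4,5,5-tetramethyl-1,3,2-dioxaborolan-2-yl)ethyl]-2-oxo, H-3 α | C=C1[C@H]2CC(=O)[C@@H]([C@H](C)B3OC(C)(C)C(C)(C)O3)[C@H]2[C@@H]([C@]2(C(=O)OC)CO2)[C@@H](OC(=O)/C=C(\C)CC)[C@@H]1OC(=O)C[C@@H](C)CC
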